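The route rests on cutting C5–N1 of the pyrrolidine-2,4-dione ring. C5 lies alpha to the C4 ketone, C3 is quaternary and N1 is an imide nitrogen. C5 and N1 are both natural donors, so C5 is carried as a diazo carbon and turned into an electrophilic rhodium carbene (polarity reversal). In the last step this carbene inserts into the imide N1–H. The ring closes, only N2 is lost, C5 is set by a chiral-acid proton relay, and no base ever meets the epimerisable product. The precursor is an open-chain 4-diazo-3-oxoacyl imide. It is assembled from dimethylmalonyl dichloride and both enantiomers of one 4,4,4-trichloro-3-methylbutanoyl building block, made on antipodal camphorsultams.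

Key step: step 10

Assumption: the facial sense of the LiCCl3 addition is taken from the chelate model of N-enoylbornane-10,2-sultams and that of the proton relay from related insertions; both auxiliaries and both acid antipodes are commercial, so a reversed sense would only swap antipodes.

Step 1
Reactants: 1 (1S)-(-)-2,10-camphorsultam [(2R)-bornane-10,2-sultam]; 2 (E)-crotonyl chloride
Product: 3 N-[(E)-but-2-enoyl]-(2R)-bornane-10,2-sultam
Conditions: NaH, toluene, 0 °C to rt; then 2
Reagents that add atoms: none
Why: N-acylation of the sodium salt of the sultam by an acid chloride (standard auxiliary loading); no stereocentre is formed and the E-alkene is kept.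

Step 2
Reactants: 3 N-[(E)-but-2-enoyl]-(2R)-bornane-10,2-sultam
Product: 4 N-[(3S)-4,4,4-trichloro-3-methylbutanoyl]-(2R)-bornane-10,2-sultam
Conditions: CHCl3, LiN(iPr)2, THF, -100 °C; add 3, -100 to -78 °C; AcOH quench at -78 °C
Reagents that add atoms: chloroform, ClC(Cl)Cl
Why: Auxiliary-controlled Michael addition of trichloromethyllithium: lithium bridging C=O and one S=O oxygen fixes the s-cis enoyl conformer, so CCl3 should add to the C-beta Si face remote from the bornane skeleton and set (3S), while the cold quench forestalls ring closure of the enolate onto CCl3.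

Step 3
Reactants: 4 N-[(3S)-4,4,4-trichloro-3-methylbutanoyl]-(2R)-bornane-10,2-sultam
Product: 5 (3S)-4,4,4-trichloro-3-methylbutanamide
Conditions: NH3 (7 M in MeOH), THF, rt
Reagents that add atoms: ammonia, N
Why: Ammonolysis of the activated N-acylsultam (acyl transfer; any methyl ester formed converges on the amide) frees the auxiliary and leaves C3 untouched because no strong base is present.

Step 4
Reactants: 6 (1R)-(+)-2,10-camphorsultam [(2S)-bornane-10,2-sultam]; 2 (E)-crotonyl chloride
Product: 7 N-[(E)-but-2-enoyl]-(2S)-bornane-10,2-sultam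
Conditions: NaH, toluene, 0 °C to rt; then 2
Reagents that add atoms: none
Why: The same N-acylation as in step 1 on the antipodal auxiliary; no stereocentre is formed.

Step 5
Reactants: 7 N-[(E)-but-2-enoyl]-(2S)-bornane-10,2-sultam
Product: 8 N-[(3R)-4,4,4-trichloro-3-methylbutanoyl]-(2S)-bornane-10,2-sultam
Conditions: CHCl3, LiN(iPr)2, THF, -100 °C; add 7, -100 to -78 °C; AcOH quench at -78 °C
Reagents that add atoms: chloroform, ClC(Cl)Cl
Why: Mirror image of step 2 (chelate-controlled Michael addition of trichloromethyllithium): attack on the C-beta Re face should set (3R).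

Step 6
Reactants: 8 N-[(3R)-4,4,4-trichloro-3-methylbutanoyl]-(2S)-bornane-10,2-sultam
Product: 9 (3R)-4,4,4-trichloro-3-methylbutanal
Conditions: iBu2AlH, CH2Cl2, -78 °C; then aq. potassium sodium tartrate
Reagents that add atoms: none
Why: Partial hydride reduction of the N-acylsultam stops at a stable aluminium hemiaminal that releases the aldehyde only on work-up; CCl3 and C3 are inert at -78 °C.

Step 7
Reactants: 9 (3R)-4,4,4-trichloro-3-methylbutanal
Product: 10 (E)-hydrazone of (3R)-4,4,4-trichloro-3-methylbutanal
Conditions: N2H4·H2O (10 equiv), EtOH, 0 °C; used at once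
Reagents that add atoms: hydrazine (as hydrate), NN
Why: Hydrazone condensation, in which the large excess of hydrazine and the low temperature suppress azine formation; C3 is not involved.

Step 8
Reactants: 10 (E)-hydrazone of (3R)-4,4,4-trichloro-3-methylbutanal; 11 dimethylmalonyl dichloride
Product: 13 (6R)-7,7,7-trichloro-4-diazo-2,2,6-trimethyl-3-oxoheptanoyl chloride, via diazoalkane 12 (not isolated)
Conditions: MnO2, MgSO4, Et2O, -15 °C, cold filtration; filtrate added slowly to 11 (3 equiv), Et3N, Et2O, -78 to 0 °C; filter, remove excess 11 in high vacuum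
Reagents that add atoms: none
Why: Dehydrogenation of the hydrazone should give diazoalkane 12, whose nucleophilic carbon is C-acylated by the acid chloride (first stage of the Arndt–Eistert sequence, Newman–Beal variant with Et3N as HCl trap); 11 has no alpha-hydrogen, so no ketene forms, and inverse addition into excess 11 limits the reaction to one acyl chloride group.

Step 9
Reactants: 5 (3S)-4,4,4-trichloro-3-methylbutanamide; 13 (6R)-7,7,7-trichloro-4-diazo-2,2,6-trimethyl-3-oxoheptanoyl chloride
Product: 14 (6R)-7,7,7-trichloro-4-diazo-2,2,6-trimethyl-3-oxo-N-[(3S)-4,4,4-trichloro-3-methylbutanoyl]heptanamide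
Conditions: 5, LiN(SiMe3)2 (2 equiv), THF, -78 °C; then 13, -78 to -20 °C; AcOH quench
Reagents that add atoms: none
Why: N-acylation of a lithium amidate by an acid chloride (mixed acyclic imide synthesis): the second equivalent of base takes up the more acidic imide N–H as it forms, 13 has no acidic C–H next to its carbonyl groups, and both CH(CH3)CCl3 centres are untouched at low temperature.

Step 10
Reactants: 14 (6R)-7,7,7-trichloro-4-diazo-2,2,6-trimethyl-3-oxo-N-[(3S)-4,4,4-trichloro-3-methylbutanoyl]heptanamide
Product: 16 (5R)-3,3-dimethyl-1-[(3S)-4,4,4-trichloro-3-methylbutanoyl]-5-[(2R)-3,3,3-trichloro-2-methylpropyl]pyrrolidine-2,4-dione, via ring enol 15 (not isolated)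
Conditions: Rh2(O2CCPh3)4 (1 mol %), (R)-6,6'-bis(2,4,6-triisopropylphenyl)-1,1'-spirobiindane-7,7'-diyl hydrogen phosphate [(R)-STRIP, 5 mol %], 4 Å MS, CH2Cl2, -40 °C, slow addition of 14
Reagents that add atoms: none
Why: Proposed new method: Rh2(O2CCPh3)4 should expel N2 from 14 to give an electrophilic carbene at C5, imide N1 adds to it, and the resulting ylide sheds rhodium and shifts its N–H proton to oxygen to give ring enol 15, which the chiral phosphoric acid tautomerises to ketone 16. The closest known reaction types are the intramolecular amide N–H insertion of alpha-diazo ketones that closes the five-membered ring of bicyclic beta-lactams and the intermolecular asymmetric N–H insertion of carbamates and amides under dirhodium/chiral Brønsted acid co-catalysis; an acyclic imide N–H combined with an alpha-alkyl diazo ketone is covered by neither. The one ring closed is the five-membered N1–C2–C3–C4–C5 ring, formally 5-exo-trig at the Rh=C5 bond and helped by the gem-dimethyl group at C3 (Thorpe–Ingold effect). C5, the only new stereocentre, is set by face-selective protonation of planar enol 15 inside the hydrogen-bonded chiral phosphate (catalyst control, the side-chain centre being too remote to interfere), and the neutral cold medium keeps it from epimerising. The step needs N-attack to outrun the 1,2-hydride shift from the neighbouring CH2 and O-attack by the C2 carbonyl: the bulky triphenylacetate ligands, the low temperature and the electron-withdrawing CCl3 group beta to the migrating C–H slow the hydride shift, while the low C–N rotation barrier of an acyclic imide lets the nitrogen lone pair turn out of conjugation with C2=O and point at C5. Quaternary C3 removes any competing enolisation or five-ring C–H insertion site.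

Compound list
1 | (1S)-(-)-2,10-camphorsultam [(2R)-bornane-10,2-sultam] | CC1(C)[C@@H]2CC[C@]13CS(=O)(=O)N[C@@H]3C2 | starting material
2 | (E)-crotonyl chloride | C/C=C/C(=O)Cl | starting material
3 | N-[(E)-but-2-enoyl]-(2R)-bornane-10,2-sultam | CC1(C)[C@@H]2CC[C@]13CS(=O)(=O)N(C(=O)/C=C/C)[C@@H]3C2 | intermediate
4 | N-[(3S)-4,4,4-trichloro-3-methylbutanoyl]-(2R)-bornane-10,2-sultam | CC1(C)[C@@H]2CC[C@]13CS(=O)(=O)N(C(=O)C[C@H](C)C(Cl)(Cl)Cl)[C@@H]3C2 | intermediate
5 | (3S)-4,4,4-trichloro-3-methylbutanamide | NC(=O)C[C@H](C)C(Cl)(Cl)Cl | intermediate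
6 | (1R)-(+)-2,10-camphorsultam [(2S)-bornane-10,2-sultam] | CC1(C)[C@H]2CC[C@@]13CS(=O)(=O)N[C@H]3C2 | starting material
7 | N-[(E)-but-2-enoyl]-(2S)-bornane-10,2-sultam | CC1(C)[C@H]2CC[C@@]13CS(=O)(=O)N(C(=O)/C=C/C)[C@H]3C2 | intermediate
8 | N-[(3R)-4,4,4-trichloro-3-methylbutanoyl]-(2S)-bornane-10,2-sultam | CC1(C)[C@H]2CC[C@@]13CS(=O)(=O)N(C(=O)C[C@@H](C)C(Cl)(Cl)Cl)[C@H]3C2 | intermediate
9 | (3R)-4,4,4-trichloro-3-methylbutanal | O=CC[C@@H](C)C(Cl)(Cl)Cl | intermediate
10 | (E)-hydrazone of (3R)-4,4,4-trichloro-3-methylbutanal | N/N=C/C[C@@H](C)C(Cl)(Cl)Cl | intermediate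
11 | dimethylmalonyl dichloride | CC(C)(C(=O)Cl)C(=O)Cl | starting material
12 | (3R)-4,4,4-trichloro-1-diazo-3-methylbutane | [N-]=[N+]=CC[C@@H](C)C(Cl)(Cl)Cl | intermediate
13 | (6R)-7,7,7-trichloro-4-diazo-2,2,6-trimethyl-3-oxoheptanoyl chloride | C[C@H](CC(=[N+]=[N-])C(=O)C(C)(C)C(=O)Cl)C(Cl)(Cl)Cl | intermediate
14 | (6R)-7,7,7-trichloro-4-diazo-2,2,6-trimethyl-3-oxo-N-[(3S)-4,4,4-trichloro-3-methylbutanoyl]heptanamide | C[C@H](CC(=[N+]=[N-])C(=O)C(C)(C)C(=O)NC(=O)C[C@H](C)C(Cl)(Cl)Cl)C(Cl)(Cl)Cl | intermediate
15 | 4-hydroxy-3,3-dimethyl-1-[(3S)-4,4,4-trichloro-3-methylbutanoyl]-5-[(2R)-3,3,3-trichloro-2-methylpropyl]-1,3-dihydro-2H-pyrrol-2-one (ring enol) | C[C@H](CC1=C(O)C(C)(C)C(=O)N1C(=O)C[C@H](C)C(Cl)(Cl)Cl)C(Cl)(Cl)Cl | intermediate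
16 | (5R)-3,3-dimethyl-1-[(3S)-4,4,4-trichloro-3-methylbutanoyl]-5-[(2R)-3,3,3-trichloro-2-methylpropyl]pyrrolidine-2,4-dione | C[C@H](C[C@@H]1C(=O)C(C)(C)C(=O)N1C(=O)C[C@H](C)C(Cl)(Cl)Cl)C(Cl)(Cl)Cl | target

Total steps: 10. Longest linear sequence: 7 steps (steps 4 to 10).

Steps most likely to fail

Step 10 (labelled step). The carbene may be lost to 1,2-hydride migration. Closure may run through the C2 carbonyl oxygen instead of nitrogen. The proton relay may show poor facial selectivity. The fallback uses known chemistry and sets out from 14. Hydrobromination (HBr in AcOH/Et2O, 0 °C) should give the alpha-bromo ketone F1 as a mixture of epimers at the bromine-bearing carbon. One equivalent of Cs2CO3 in MeCN at 0 °C then forms the imide anion. Its in-plane nitrogen lone pair displaces bromide (intramolecular Gabriel-type alkylation, 5-exo-tet) to give 16 together with its C5 epimer F2. The two are separated by chromatography, and F2 is re-equilibrated with catalytic DBU and recycled. The fallback rejoins the route at 16.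

Step 8. The unstabilised diazoalkane may be lost before it is acylated, through azine formation during the oxidation, protonation or 1,2-hydride shift. The fallback sets out from 9 and avoids the free hydrazone. Condensation with 2-(trifluoromethyl)benzenesulfonyl hydrazide should give the crystalline N-sulfonylhydrazone F3. NaH in CH2Cl2 at -40 to 0 °C then triggers a low-temperature Bamford–Stevens fragmentation, and the insoluble sulfinate is filtered off. The fallback rejoins at 12, which is acylated by 11 as before.

Step 9. Acyl transfer at the neopentyl-type carbonyl may be slow. O-acylation may be followed by dehydration of the amide. Proton exchange between the product and the amidate may stall conversion. The fallback reverses the roles of the partners and sets out from 13 and 4. Quenching 13 with NH3 in THF at -78 °C should give the diazo keto primary amide F4. In parallel, 4 is hydrolysed (LiOH, H2O2, THF–H2O, 0 °C) to (3S)-4,4,4-trichloro-3-methylbutanoic acid F5. This acid is esterified (C6F5OH, DCC) to its pentafluorophenyl ester F6. Deprotonation of F4 with LiN(SiMe3)2 and acyl transfer from the unhindered active ester F6 should deliver the imide. The fallback rejoins at 14.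

Further compounds
F1 | step 10 | (6R)-4-bromo-7,7,7-trichloro-2,2,6-trimethyl-3-oxo-N-[(3S)-4,4,4-trichloro-3-methylbutanoyl]heptanamide (both C4 epimers) | C[C@H](CC(Br)C(=O)C(C)(C)C(=O)NC(=O)C[C@H](C)C(Cl)(Cl)Cl)C(Cl)(Cl)Cl
F2 | step 10 | (5S)-3,3-dimethyl-1-[(3S)-4,4,4-trichloro-3-methylbutanoyl]-5-[(2R)-3,3,3-trichloro-2-methylpropyl]pyrrolidine-2,4-dione | C[C@H](C[C@H]1C(=O)C(C)(C)C(=O)N1C(=O)C[C@H](C)C(Cl)(Cl)Cl)C(Cl)(Cl)Cl
F3 | step 8 | (E)-N'-[(3R)-4,4,4-trichloro-3-methylbutylidene]-2-(trifluoromethyl)benzenesulfonohydrazide | FC(F)(F)c1ccccc1S(=O)(=O)N/N=C/C[C@@H](C)C(Cl)(Cl)Cl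
F4 | step 9 | (6R)-7,7,7-trichloro-4-diazo-2,2,6-trimethyl-3-oxoheptanamide | C[C@H](CC(=[N+]=[N-])C(=O)C(C)(C)C(N)=O)C(Cl)(Cl)Cl
F5 | step 9 | (3S)-4,4,4-trichloro-3-methylbutanoic acid | OC(=O)C[C@H](C)C(Cl)(Cl)Cl
F6 | step 9 | pentafluorophenyl (3S)-4,4,4-trichloro-3-methylbutanoate | O=C(C[C@H](C)C(Cl)(Cl)Cl)Oc1c(F)c(F)c(F)c(F)c1F
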